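I carry one number through these flasks: the target share, which is target divided by the substrate that has left its free form. In south-west, south and north the substrate is charged in the smaller amount, so there it is the limiting reagent. Its balance puts what has left into dormant form, intermediate, target, isomer and over-reaction product.

| flask | substrate | reagent | remark | time |
|---|---|---|---|---|
| zeta | 27 mM | 18 mM | run made earlier |  |
| epsilon | 27 mM | 70 mM | run made earlier |  |
| eta | 54 mM | 35.1 mM | run made earlier |  |
| south-west | 27 mM | 35.1 mM |  | 40 min |
| south | 27 mM | 35.1 mM |  | 52 min |
| north | 27 mM | 35.1 mM |  | 68 min |

- zeta (time / min: target / %, substrate / %): 2.50: 0, 83.7; 5.00: 1.7, 71.1; 10.0: 2.1, 56.6; 15.0: 4.0, 48.6; 30.0: 6.0, 39.6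
- epsilon (time / min: target / %, substrate / %): 6.00: 3.7, 46.9; 12.0: 6.5, 28.3; 20.0: 10.3, 18.2; 25.0: 10.9, 14.7; 30.0: 10.5, 12.0
- eta (time / min: target / %, substrate / %): 2.50: 0, 79.5; 5.00: 1.4, 65.7; 10.0: 3.5, 48.5; 15.0: 5.7, 41.1; 30.0: 8.6, 32.1

(standard deviation of a reading: 0.5 percentage points)

- steps under discussion: substrate + reagent -> intermediate + released group; intermediate <-> target; intermediate <-> isomer of the product; substrate <-> dormant form; reagent + target -> over-reaction product

- which of the two there is more of at the end, south-west (target / isomer of the product)
- which of the two there is more of at the end, south (target / isomer of the product)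
- which of the two there is more of at the end, north (target / isomer of the product)
- target at the end, in percent of the substrate charged, south-west
- target at the end, in percent of the substrate charged, south
- target at the end, in percent of the substrate charged, north

I turn the reagent first. By hand, more reagent takes out more substrate. At 30.0 min, zeta leaves 39.6 % and epsilon 12.0 %, while target reads 6.0 % and 10.5 %. The shares are 9.93 % in zeta and 11.9 % in epsilon, so from zeta to epsilon the share grows by a smaller factor than the target does.

Next I turn both charges together: eta holds twice the substrate of zeta and twice its reagent. By hand, that should matter little to a share. Eta at 30.0 min gives 12.7 %, more than zeta gives.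

Time comes last. By hand, target should keep rising, but epsilon reads 10.9 % at 25.0 min and 10.5 % at 30.0 min, with a scatter of 0.5 percentage points.

So I need the substrate left, and I match reagent charge times time against epsilon. South-west gives 84.2 M·s, nearly the same as epsilon at 20.0 min, which leaves 18.2 %. South gives 110 M·s, a little past epsilon at 25.0 min, which leaves 14.7 %. North gives 143 M·s, past epsilon's last reading of 12.0 %. South-west, south and north have the smaller reagent charge, so I expect their reagent to fall further in proportion, and I take these figures as low.

My share then gives 9.73 %, 10.2 % and 10.5 %, probably a little high.

The forecast differs slightly: 10 % (8.3 % to 11.8 %), 10.3 % (8.2 % to 12.5 %) and 10.3 % (7.8 % to 13 %). It names the isomer of the product as the larger in south-west, south and north, reasoning that “the intermediate is probably draining mainly elsewhere”. I cannot read the isomer, and I take the same side.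

The flasks give target 9.27 % in south-west, 9.36 % in south and 8.95 % in north. The isomer stands at 15.0 %, 20.2 % and 26.6 %.

    substrate + reagent → intermediate + released group (k = 1.32 M⁻¹ min⁻¹)
    intermediate ⇌ target (K = 0.410, k = 0.0467 min⁻¹)
    intermediate ⇌ isomer of the product (K = 44.0, k = 0.0167 min⁻¹)
    substrate ⇌ dormant form (K = 0.742, k = 0.0553 min⁻¹)
    reagent + target → over-reaction product (k = 0.905 M⁻¹ min⁻¹)

With the substrate actually left in south, 20 %, the share gives 9.52 % against 9.36 %. The neighbour flask with 60 mM of reagent leaves 9.3 %, so the share gives 10.8 % against 9.79 %. South has not come to rest at 52 min: intermediate stands at 25.6 %. Ten times the time, 520 min, takes the isomer from 20.2 % to 73.5 % and the target down to 1.00 %.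

The earlier runs and the new flask are simulated for substances that don't exist, noise included.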